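Daucane numbering: C1 quaternary methyl carbon, C4 isopropyl carbinol, C5 ring-fusion CH, C6 ester carbinol, C7=C8, C9 allylic carbinol, C10 methylene. The route rests on closing the seven-membered ring at C9–C10. It exploits the 1,4-relationship of the oxygens on C6 and C9 across C7–C8 and the neopentyl position of C10: the precursor is a cyclopentane (cut from (R)-terpinen-4-ol by ring contraction) carrying an iodomethyl group on C1 and an α-methylene-γ-butyrolactone on C5. Iodine–lithium exchange and attack of C10 on the lactone carbonyl C9 give an oxygen-bridged hemiketal whose collapse delivers the hydroazulene, the C9 ketone and the free C6 hydroxyl in one operation.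

Key step: step 9

Assumption: (R)-(−)-terpinen-4-ol is taken as a commercial starting material of high enantiomeric purity; the labels C1 to C15 used below follow the daucane numbering of the overview.

Step 1
Reactants: 1 (1R)-4-methyl-1-(propan-2-yl)cyclohex-3-en-1-ol
Product: 2 triethyl{[(1R)-4-methyl-1-(propan-2-yl)cyclohex-3-en-1-yl]oxy}silane
Conditions: Et3SiOTf, 2,6-lutidine, CH2Cl2, −78 to 0 °C
Reagents that add atoms: triethylsilyl trifluoromethanesulfonate, CC[Si](CC)(CC)OS(=O)(=O)C(F)(F)F
Why: Silyl ether formation with a silyl triflate protects the tertiary alcohol so that the β-oxygenated carbonyl compounds that follow cannot undergo retro-aldol cleavage, and no stereocenter is touched.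

Step 2
Reactants: 2 triethyl{[(1R)-4-methyl-1-(propan-2-yl)cyclohex-3-en-1-yl]oxy}silane
Product: 4 (5S)-2-methyl-5-(propan-2-yl)-5-[(triethylsilyl)oxy]cyclohex-2-en-1-one, via allylic alcohol 3 (not isolated)
Conditions: SeO2 (0.5 equiv), t-BuOOH, CH2Cl2, 25 °C; then MnO2, CH2Cl2, 25 °C
Reagents that add atoms: tert-butyl hydroperoxide, CC(C)(C)OO
Why: SeO2 allylic oxidation (ene reaction then 2,3-sigmatropic shift) should place oxygen on the ring methylene C6 beside the methyl-bearing alkene carbon without a symmetric allyl intermediate, so the C4 configuration is kept, and MnO2 then oxidises the allylic alcohol to the enone.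

Step 3
Reactants: 4 (5S)-2-methyl-5-(propan-2-yl)-5-[(triethylsilyl)oxy]cyclohex-2-en-1-one
Product: 6 (2R,5S)-2-(hydroxymethyl)-2-methyl-5-(propan-2-yl)-5-[(triethylsilyl)oxy]cyclohexan-1-one, via lithium enolate 5 (not isolated)
Conditions: Li, liquid NH3, THF, t-BuOH (1 equiv), −78 °C; isoprene; NH3 removed; CH2O (gas), THF, −78 °C; aq. NH4Cl
Reagents that add atoms: formaldehyde, C=O
Why: Dissolving-metal reductive alkylation of the enone gives the C1 enolate regiospecifically and formaldehyde should add axially, cis to the equatorial isopropyl group on C4 (the sense known for alkylation of dihydrocarvone enolates), which sets the quaternary center C1 with the future C10 trans to the silyloxy group.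

Step 4
Reactants: 6 (2R,5S)-2-(hydroxymethyl)-2-methyl-5-(propan-2-yl)-5-[(triethylsilyl)oxy]cyclohexan-1-one
Product: 7 (2S,5S)-2-(iodomethyl)-2-methyl-5-(propan-2-yl)-5-[(triethylsilyl)oxy]cyclohexan-1-one
Conditions: PPh3, I2, imidazole, toluene, 70 °C
Reagents that add atoms: iodine, II
Why: Appel-type iodination of the primary neopentyl alcohol proceeds by displacement of the alkoxyphosphonium group without rearrangement, and the β-iodo ketone cannot eliminate because C1 carries no hydrogen.

Step 5
Reactants: 7 (2S,5S)-2-(iodomethyl)-2-methyl-5-(propan-2-yl)-5-[(triethylsilyl)oxy]cyclohexan-1-one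
Product: 9 (3R,6S)-2-diazo-6-(iodomethyl)-6-methyl-3-(propan-2-yl)-3-[(triethylsilyl)oxy]cyclohexan-1-one, via trifluoroacetyl ketone 8 (not isolated)
Conditions: LiN(SiMe3)2, THF, −78 °C; CF3CO2CH2CF3; then MsN3, Et3N, H2O, MeCN, 25 °C
Reagents that add atoms: methanesulfonyl azide, CS(=O)(=O)N=[N+]=[N-]
Why: Regitz-type detrifluoroacetylative diazo transfer should work because C5 is the only enolisable position of the ketone and the lithium enolate with its β-silyloxy group is stable at −78 °C.

Step 6
Reactants: 9 (3R,6S)-2-diazo-6-(iodomethyl)-6-methyl-3-(propan-2-yl)-3-[(triethylsilyl)oxy]cyclohexan-1-one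
Product: 12 methyl (1R,2R,5S)-2-hydroxy-5-(iodomethyl)-5-methyl-2-(propan-2-yl)cyclopentane-1-carboxylate, via ketene 10 (not isolated), via silyl ether ester 11 (not isolated)
Conditions: hν (350 nm), MeOH, 0 °C; then NaOMe (0.3 equiv), MeOH, 25 °C; then HCl (1 mol/L in MeOH), 25 °C
Reagents that add atoms: methanol, CO
Why: Photochemical Wolff rearrangement contracts the ring by migration of C1 to C5 with retention, methanol traps the ketene, methoxide should equilibrate C5 to the ester that lies trans to both the isopropyl and the iodomethyl group (C5–H cis to isopropyl), and acid removes the silyl group.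

Step 7
Reactants: 12 methyl (1R,2R,5S)-2-hydroxy-5-(iodomethyl)-5-methyl-2-(propan-2-yl)cyclopentane-1-carboxylate
Product: 13 (1R,2R,5S)-2-hydroxy-5-(iodomethyl)-5-methyl-2-(propan-2-yl)cyclopentane-1-carbaldehyde
Conditions: i-Bu2AlH (2.5 equiv), CH2Cl2, −78 °C; aq. KNaC4H4O6
Reagents that add atoms: none
Why: In this partial ester reduction the aluminium alkoxide of the neighbouring hydroxyl should chelate and stabilise the tetrahedral intermediate at −78 °C, so that the aldehyde is released only on work-up and C5 is unchanged.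

Step 8
Reactants: 13 (1R,2R,5S)-2-hydroxy-5-(iodomethyl)-5-methyl-2-(propan-2-yl)cyclopentane-1-carbaldehyde; 14 ethyl 2-(bromomethyl)prop-2-enoate
Product: 16 (5S)-5-[(1S,2R,5S)-2-hydroxy-5-(iodomethyl)-5-methyl-2-(propan-2-yl)cyclopentyl]-3-methylideneoxolan-2-one, via hydroxy ester 15 (not isolated)
Conditions: indium powder, THF/H2O (1:1), 25 °C; then TsOH (cat.), CH2Cl2, 25 °C
Reagents that add atoms: none
Why: Barbier allylation with the allylindium reagent should run under chelation by the β-hydroxyl, the nucleophile attacking the aldehyde face turned away from the quaternary C1 to give the (S)-carbinol at C6, and the γ-hydroxy ester then lactonises.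

Step 9
Reactants: 16 (5S)-5-[(1S,2R,5S)-2-hydroxy-5-(iodomethyl)-5-methyl-2-(propan-2-yl)cyclopentyl]-3-methylideneoxolan-2-one
Product: 19 (1R,3aR,8S,8aS)-1,8-dihydroxy-3a-methyl-6-methylidene-1-(propan-2-yl)octahydroazulen-5(1H)-one, via alkyllithium 17 (not isolated), via bridged lithium hemiketal 18 (not isolated)
Conditions: t-BuLi (3.2 equiv), Et2O/pentane, −100 to −40 °C; aq. NH4Cl
Reagents that add atoms: none
Why: t-BuLi first deprotonates the tertiary hydroxyl and then exchanges the primary neopentyl iodide for lithium (the second equivalent destroys t-BuI); the C10 carbanion, which has no β-hydrogen to lose, adds to the lactone carbonyl C9, and the lithium hemiketal 18 opens on protonation to the C9 ketone and the C6 hydroxyl. The closest known reaction type is the Parham cyclisation, here an intramolecular nucleophilic acyl substitution of an iodoalkyl lactone that amounts to an anionic ring expansion. The carbonyl addition is 6-exo-trig for the oxygen-containing ring C9–O–C6–C5–C1–C10 (7-exo-trig for the carbocycle C1–C5–C6–C7–C8–C9–C10) and gives an 8-oxabicyclo[3.2.1]octane whose C9–O bond then breaks. No new stereocenter survives, because the bridged hemiketal carbon C9 becomes trigonal; C1, C4, C5 and C6 are untouched, and the trans ring fusion follows from the trans arrangement of C10 and C6 on the cyclopentane. The step needs halogen–lithium exchange to outrun addition of t-BuLi to the lactone, and 1,2-addition of C10 to beat 1,4-addition to the α-methylene lactone; the first is secured by the very fast exchange of primary iodides at −100 °C, the second by the hard alkyllithium and by a six-membered transition state for carbonyl attack against a seven-membered one for attack at the exocyclic methylene carbon. A second addition is excluded because the tetrahedral alkoxide persists until the quench.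

Step 10
Reactants: 19 (1R,3aR,8S,8aS)-1,8-dihydroxy-3a-methyl-6-methylidene-1-(propan-2-yl)octahydroazulen-5(1H)-one; 20 4-methoxybenzoyl chloride
Product: 21 (1R,3aR,8S,8aS)-1-hydroxy-3a-methyl-6-methylidene-5-oxo-1-(propan-2-yl)decahydroazulen-8-yl 4-methoxybenzoate
Conditions: Et3N, DMAP (cat.), CH2Cl2, 25 °C
Reagents that add atoms: none
Why: DMAP-catalysed acylation should esterify the secondary C6 hydroxyl of the open hydroxy ketone form, which is far more reactive than the tertiary C4 hydroxyl.

Step 11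
Reactants: 21 (1R,3aR,8S,8aS)-1-hydroxy-3a-methyl-6-methylidene-5-oxo-1-(propan-2-yl)decahydroazulen-8-yl 4-methoxybenzoate
Product: 22 (1R,3aR,8S,8aS)-1-hydroxy-3a,6-dimethyl-5-oxo-1-(propan-2-yl)-1,2,3,3a,4,5,8,8a-octahydroazulen-8-yl 4-methoxybenzoate
Conditions: RhCl3·3H2O (5 mol%), EtOH, 75 °C
Reagents that add atoms: none
Why: Rhodium hydride alkene isomerisation should move the exocyclic double bond of the α-methylene ketone into the ring to give the more substituted 2-methyl enone (C7=C8), the only endocyclic conjugated position since C10 lies on the other side of the carbonyl.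

Step 12
Reactants: 22 (1R,3aR,8S,8aS)-1-hydroxy-3a,6-dimethyl-5-oxo-1-(propan-2-yl)-1,2,3,3a,4,5,8,8a-octahydroazulen-8-yl 4-methoxybenzoate
Product: 23 (1R,3aR,5R,8S,8aS)-1,5-dihydroxy-3a,6-dimethyl-1-(propan-2-yl)-1,2,3,3a,4,5,8,8a-octahydroazulen-8-yl 4-methoxybenzoate
Conditions: NaBH4, CeCl3·7H2O, MeOH, −40 °C
Reagents that add atoms: none
Why: Luche 1,2-reduction of the enone should deliver hydride to the face of C9 opposite the angular methyl group on C1, giving the (9R)-allylic alcohol cis to that methyl group while the aryl ester survives.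

Compound list

1 | (1R)-4-methyl-1-(propan-2-yl)cyclohex-3-en-1-ol, (R)-terpinen-4-ol | CC1=CC[C@@](O)(C(C)C)CC1 | starting material
2 | triethyl{[(1R)-4-methyl-1-(propan-2-yl)cyclohex-3-en-1-yl]oxy}silane | CC1=CC[C@@](O[Si](CC)(CC)CC)(C(C)C)CC1 | intermediate
3 | (5S)-2-methyl-5-(propan-2-yl)-5-[(triethylsilyl)oxy]cyclohex-2-en-1-ol (both C1 epimers) | CC1=CC[C@@](O[Si](CC)(CC)CC)(C(C)C)CC1O | intermediate
4 | (5S)-2-methyl-5-(propan-2-yl)-5-[(triethylsilyl)oxy]cyclohex-2-en-1-one | CC1=CC[C@@](O[Si](CC)(CC)CC)(C(C)C)CC1=O | intermediate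
5 | lithium (5S)-2-methyl-5-(propan-2-yl)-5-[(triethylsilyl)oxy]cyclohex-1-en-1-olate | [Li]OC1=C(C)CC[C@@](O[Si](CC)(CC)CC)(C(C)C)C1 | intermediate
6 | (2R,5S)-2-(hydroxymethyl)-2-methyl-5-(propan-2-yl)-5-[(triethylsilyl)oxy]cyclohexan-1-one (hydroxymethyl cis to isopropyl) | OC[C@@]1(C)CC[C@@](O[Si](CC)(CC)CC)(C(C)C)CC1=O | intermediate
7 | (2S,5S)-2-(iodomethyl)-2-methyl-5-(propan-2-yl)-5-[(triethylsilyl)oxy]cyclohexan-1-one | IC[C@@]1(C)CC[C@@](O[Si](CC)(CC)CC)(C(C)C)CC1=O | intermediate
8 | (3R,6S)-6-(iodomethyl)-6-methyl-3-(propan-2-yl)-2-(trifluoroacetyl)-3-[(triethylsilyl)oxy]cyclohexan-1-one (enolised) | IC[C@@]1(C)CC[C@@](O[Si](CC)(CC)CC)(C(C)C)C(C(=O)C(F)(F)F)C1=O | intermediate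
9 | (3R,6S)-2-diazo-6-(iodomethyl)-6-methyl-3-(propan-2-yl)-3-[(triethylsilyl)oxy]cyclohexan-1-one | IC[C@@]1(C)CC[C@@](O[Si](CC)(CC)CC)(C(C)C)C(=[N+]=[N-])C1=O | intermediate
10 | {(2S,5R)-2-(iodomethyl)-2-methyl-5-(propan-2-yl)-5-[(triethylsilyl)oxy]cyclopentylidene}methanone (ketene) | O=C=C1[C@](O[Si](CC)(CC)CC)(C(C)C)CC[C@]1(C)CI | intermediate
11 | methyl (1R,2R,5S)-5-(iodomethyl)-5-methyl-2-(propan-2-yl)-2-[(triethylsilyl)oxy]cyclopentane-1-carboxylate | COC(=O)[C@H]1[C@](O[Si](CC)(CC)CC)(C(C)C)CC[C@]1(C)CI | intermediate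
12 | methyl (1R,2R,5S)-2-hydroxy-5-(iodomethyl)-5-methyl-2-(propan-2-yl)cyclopentane-1-carboxylate | COC(=O)[C@H]1[C@](O)(C(C)C)CC[C@]1(C)CI | intermediate
13 | (1R,2R,5S)-2-hydroxy-5-(iodomethyl)-5-methyl-2-(propan-2-yl)cyclopentane-1-carbaldehyde | O=C[C@H]1[C@](O)(C(C)C)CC[C@]1(C)CI | intermediate
14 | ethyl 2-(bromomethyl)prop-2-enoate | CCOC(=O)C(=C)CBr | starting material
15 | ethyl (4S)-4-hydroxy-4-[(1S,2R,5S)-2-hydroxy-5-(iodomethyl)-5-methyl-2-(propan-2-yl)cyclopentyl]-2-methylidenebutanoate | CCOC(=O)C(=C)C[C@H](O)[C@H]1[C@](O)(C(C)C)CC[C@]1(C)CI | intermediate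
16 | (5S)-5-[(1S,2R,5S)-2-hydroxy-5-(iodomethyl)-5-methyl-2-(propan-2-yl)cyclopentyl]-3-methylideneoxolan-2-one | C=C1C[C@H](OC1=O)[C@H]2[C@](O)(C(C)C)CC[C@]2(C)CI | intermediate
17 | lithium alkoxide of 16 in which the iodine on C10 is replaced by lithium | C=C1C[C@H](OC1=O)[C@H]2[C@](O[Li])(C(C)C)CC[C@]2(C)C[Li] | intermediate
18 | dilithium salt of the bridged hemiketal (8-oxabicyclo[3.2.1]octane, oxygen bridge from C6 to C9, fused cyclopentane) | C=C1C[C@@H]2O[C@@]1(O[Li])C[C@@]1(C)CC[C@@](O[Li])(C(C)C)[C@H]21 | intermediate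
19 | (1R,3aR,8S,8aS)-1,8-dihydroxy-3a-methyl-6-methylidene-1-(propan-2-yl)octahydroazulen-5(1H)-one | C=C1C[C@H](O)[C@H]2[C@](O)(C(C)C)CC[C@]2(C)CC1=O | intermediate
20 | 4-methoxybenzoyl chloride | COc1ccc(cc1)C(Cl)=O | starting material
21 | (1R,3aR,8S,8aS)-1-hydroxy-3a-methyl-6-methylidene-5-oxo-1-(propan-2-yl)decahydroazulen-8-yl 4-methoxybenzoate | C=C1C[C@H](OC(=O)c3ccc(OC)cc3)[C@H]2[C@](O)(C(C)C)CC[C@]2(C)CC1=O | intermediate
22 | (1R,3aR,8S,8aS)-1-hydroxy-3a,6-dimethyl-5-oxo-1-(propan-2-yl)-1,2,3,3a,4,5,8,8a-octahydroazulen-8-yl 4-methoxybenzoate | CC1=C[C@H](OC(=O)c3ccc(OC)cc3)[C@H]2[C@](O)(C(C)C)CC[C@]2(C)CC1=O | intermediate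
23 | (1R,3aR,5R,8S,8aS)-1,5-dihydroxy-3a,6-dimethyl-1-(propan-2-yl)-1,2,3,3a,4,5,8,8a-octahydroazulen-8-yl 4-methoxybenzoate | COc1ccc(C(=O)O[C@H]2C=C(C)[C@H](O)C[C@@]3(C)CC[C@@](O)(C(C)C)[C@H]23)cc1 | target

Total step count: 12. Longest linear sequence: 12 steps (1 to 23).

Steps most likely to fail:

The key step (step 9) is the most exposed. t-BuLi may add to the lactone or to its methylene group before the exchange is complete, or the C10 carbanion may add in a conjugate sense. The fallback sets out from 16 and avoids an organolithium. Reduction with i-Bu2AlH at −78 °C should give the lactol (5S)-5-[(1S,2R,5S)-2-hydroxy-5-(iodomethyl)-5-methyl-2-(propan-2-yl)cyclopentyl]-3-methylideneoxolan-2-ol F1. Its open hydroxy aldehyde form is then closed at C9–C10 by an intramolecular Nozaki–Hiyama–Kishi-type alkylchromium addition (CrCl2, catalytic Co(C32H16N8), DMF). This should give (1R,3aR,8S,8aS)-3a-methyl-6-methylidene-1-(propan-2-yl)decahydroazulene-1,5,8-triol F2 as C5 epimers of the azulene numbering. MnO2 then oxidises only the allylic hydroxyl, which returns the route to 19.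

Step 6 may lose material through carbene side reactions in the photolysis or through incomplete equilibration at C5.

Step 8 may give poor facial selectivity at C6 if chelation is weak for this hindered aldehyde. The fallback sets out from 13 and moves the control to a reagent. The unselective allylation gives ethyl 4-hydroxy-4-[(1S,2R,5S)-2-hydroxy-5-(iodomethyl)-5-methyl-2-(propan-2-yl)cyclopentyl]-2-methylidenebutanoate F3 as C4 epimers of the butanoate chain. Dess–Martin periodinane oxidises it to ethyl 4-[(1R,2R,5S)-2-hydroxy-5-(iodomethyl)-5-methyl-2-(propan-2-yl)cyclopentyl]-2-methylidene-4-oxobutanoate F4. CBS reduction with (R)-2-methyl-CBS-oxazaborolidine and BH3·SMe2 should then give the (S)-carbinol 15, which lactonises to 16.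

Further compounds

F1 | step 9 | (5S)-5-[(1S,2R,5S)-2-hydroxy-5-(iodomethyl)-5-methyl-2-(propan-2-yl)cyclopentyl]-3-methylideneoxolan-2-ol | C=C1C[C@H](OC1O)[C@H]2[C@](O)(C(C)C)CC[C@]2(C)CI
F2 | step 9 | (1R,3aR,8S,8aS)-3a-methyl-6-methylidene-1-(propan-2-yl)decahydroazulene-1,5,8-triol (C5 epimers) | C=C1C[C@H](O)[C@H]2[C@](O)(C(C)C)CC[C@]2(C)CC1O
F3 | step 8 | ethyl 4-hydroxy-4-[(1S,2R,5S)-2-hydroxy-5-(iodomethyl)-5-methyl-2-(propan-2-yl)cyclopentyl]-2-methylidenebutanoate (C4 epimers) | CCOC(=O)C(=C)CC(O)[C@H]1[C@](O)(C(C)C)CC[C@]1(C)CI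
F4 | step 8 | ethyl 4-[(1R,2R,5S)-2-hydroxy-5-(iodomethyl)-5-methyl-2-(propan-2-yl)cyclopentyl]-2-methylidene-4-oxobutanoate | CCOC(=O)C(=C)CC(=O)[C@H]1[C@](O)(C(C)C)CC[C@]1(C)CI
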